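**Strategy.** The 2,3,4,7-tetrahydrooxepine (O1, C2–C7) is built by inserting one carbon into a six-membered cyclic enol ether. The ring segment C5=C6–C7–O1 is a dihydropyran enol ether C5=C7–O1 with C6 placed between its alkene carbon and its oxygen-bearing carbon, and C6 is also the carbon that carries the side chain. In one operation, silver-assisted opening of the dibromocarbene adduct in methanol enlarges the ring, places the alkene at C5=C6 and leaves bromine on C6 as the coupling handle. The precursor is an (S)-7,7-dibromo-2-oxabicyclo[4.1.0]heptane whose quaternary carbon bears a tert-butyl ester (future acid) and a methyl-ester arm (future aryl ketone).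

Key step: step 7

Remark: 15 should form as two cis-fused diastereomers and 17 as two C7 epimers; both mixtures are carried on because these centres are destroyed in steps 7 and 8, and one isomer of each is drawn.

**Step 1**
Reactants: 1 5-bromopent-1-ene; 2 di-tert-butyl oxalate
Product: 4 tert-butyl 2-oxohept-6-enoate, via pent-4-enylmagnesium bromide 3 (not isolated)
Conditions: Mg, THF, rt; then added to 2 (1.5 equiv), THF, −78 °C
Reagents that add atoms: none
Why: Grignard acylation by one ester group of the oxalate: at −78 °C the magnesium-chelated tetrahedral adduct persists until quench and the bulky tert-butyl groups slow a second addition, so the α-keto ester should be obtained; no stereocentre is formed.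

**Step 2**
Reactants: 5 methyl acetate
Product: 7 1-methoxy-1-(trimethylsilyloxy)ethene, via lithium enolate 6 (not isolated)
Conditions: LiN(i-Pr)2, THF, −78 °C; then TMSCl, −78 °C → rt; distil
Reagents that add atoms: chlorotrimethylsilane, C[Si](C)(C)Cl
Why: O-silylation of the lithium ester enolate is the standard entry to ketene silyl acetals for the Mukaiyama aldol reaction, and any C-silylated isomer is inert in step 3.

**Step 3**
Reactants: 4 tert-butyl 2-oxohept-6-enoate; 7 1-methoxy-1-(trimethylsilyloxy)ethene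
Product: 9 1-tert-butyl 4-methyl (2S)-2-hydroxy-2-(pent-4-en-1-yl)butanedioate, via silyl ether 8 (not isolated)
Conditions: Cu(OTf)2 (10 mol%), (S,S)-t-Bu-box [2,2'-(propane-2,2-diyl)bis((4S)-4-tert-butyl-4,5-dihydrooxazole)] (11 mol%), THF, −78 °C; then 1 M HCl
Reagents that add atoms: none
Why: Mukaiyama aldol addition to an α-keto ester held through both carbonyl oxygens on the square-planar divalent copper–bis(oxazoline) complex: a tert-butyl group of the (S,S)-ligand screens the re face of the ketone, so the ketene acetal should add to the si face and set C2 as S (sense taken by analogy with pyruvate esters and to be confirmed on 9; the (R,R)-ligand is equally available), and the tert-butyl keto ester is chosen so that the C2 carboxyl stays inert to every nucleophile used later.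

**Step 4**
Reactants: 9 hydroxy diester
Product: 11 tert-butyl (2S)-6-hydroxy-2-(2-methoxy-2-oxoethyl)oxane-2-carboxylate, via hydroxy aldehyde 10 (not isolated)
Conditions: O3, CH2Cl2, −78 °C; then PPh3, −78 °C → rt
Reagents that add atoms: ozone, [O-][O+]=O
Why: Ozonolysis with reductive work-up cleaves only the terminal alkene, and the resulting δ-hydroxy aldehyde closes spontaneously to the six-membered lactol, which makes the tertiary hydroxyl the future ring oxygen O1 without touching C2.

**Step 5**
Reactants: 11 lactol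
Product: 13 tert-butyl (2S)-2-(2-methoxy-2-oxoethyl)-3,4-dihydro-2H-pyran-2-carboxylate, via anomeric mesylate 12 (not isolated)
Conditions: MsCl, Et3N (excess), CH2Cl2, −20 °C → reflux
Reagents that add atoms: none
Why: Lactol dehydration through the anomeric mesylate (ionisation to the oxocarbenium ion and loss of a C5 proton, the usual lactol-to-glycal elimination) should give the cyclic enol ether; C2 is not involved.

**Step 6**
Reactants: 13 dihydropyran diester; 14 bromoform
Product: 15 tert-butyl (1S,3S,6R)-7,7-dibromo-3-(2-methoxy-2-oxoethyl)-2-oxabicyclo[4.1.0]heptane-3-carboxylate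
Conditions: KOt-Bu (added in portions to excess 14), pentane, −20 → 0 °C; used crude
Reagents that add atoms: none
Why: Cheletropic [2+1] addition of dibromocarbene, generated from bromoform by α-elimination, to the electron-rich enol ether is necessarily cis; the facial ratio is irrelevant, and free alkoxide is kept scarce (base added slowly to excess bromoform in a hydrocarbon at low temperature) so that the methyl ester arm is neither exchanged nor enolised, while tert-butoxide cannot alter the tert-butyl ester.

**Step 7**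
Reactants: 15 dibromocyclopropane
Product: 17 tert-butyl (2S,7S)-6-bromo-7-methoxy-2-(2-methoxy-2-oxoethyl)-2,3,4,7-tetrahydrooxepine-2-carboxylate, via oxocarbenium ion 16 (not isolated)
Conditions: AgOAc (1.5 equiv), MeOH, 0 °C → rt, dark
Reagents that add atoms: methanol, CO
Why: Silver ion removes the endo bromide of 15 while the C1–C6 bond shared by the two rings (bicycle numbering) opens in a disrotatory two-electron electrocyclic process (Woodward–Hoffmann–DePuy rule: the groups cis to the leaving group turn inward), the only sense that gives the cis,cis-allyl cation a seven-membered ring can hold, and donation from the ring oxygen lets this happen near room temperature. The closest known reaction type is the silver- or base-promoted ring expansion of gem-dihalocyclopropanated glycals and dihydropyrans in alcohols to 2-alkoxy-3-halo-tetrahydrooxepines. The oxepine is not formed by a cyclisation: the six-membered ring grows by one atom because the fusion bond is cleaved, so no closure mode in the Baldwin sense applies. The only new stereocentre, the acetal carbon C7, is uncontrolled (methanol can add to either face of cation 16) and is removed in step 8. The selectivity that matters is regiochemical, methanol at C7 and not at C5, and it is secured by O1, which localises the positive charge on C7 as an oxocarbenium ion, leaving the alkene at C5=C6 and bromine on C6. Both cyclopropane diastereomers carry an endo bromide and should converge on the same cation, while the quaternary C2 is a spectator.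

**Step 8**
Reactants: 17 bromo methoxy oxepine
Product: 18 tert-butyl (2S)-6-bromo-2-(2-methoxy-2-oxoethyl)-2,3,4,7-tetrahydrooxepine-2-carboxylate
Conditions: Et3SiH (3 equiv), BF3·OEt2 (1.5 equiv), CH2Cl2, −78 → −30 °C
Reagents that add atoms: none
Why: Ionic hydrogenation of the mixed acetal: BF3 removes the methoxy group (the ring oxygen, flanked by the ester-bearing C2, is the poorer Lewis base), which returns the molecule to oxocarbenium ion 16 already met in step 7, and Et3SiH delivers hydride to its carbon C7 as in reductive Ferrier-type deoxygenations, which erases the acetal centre; low temperature spares the tert-butyl ester, and the step precedes the coupling so that no nucleophilic alkene is present to trap the cation.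

**Step 9**
Reactants: 19 5-bromo-2-methylpent-2-ene
Product: 20 (2E)-5-bromo-2-methylpent-2-en-1-ol
Conditions: SeO2 (cat.), t-BuOOH, CH2Cl2, rt
Reagents that add atoms: selenium dioxide, O=[Se]=O (catalytic oxygen carrier); tert-butyl hydroperoxide, CC(C)(C)OO (terminal oxygen source)
Why: Catalytic SeO2 allylic oxidation (ene reaction followed by [2,3]-sigmatropic shift) of a gem-dimethyl trisubstituted alkene selectively hydroxylates the methyl group trans to the chain, which fixes the E geometry of the side chain; the primary bromide is inert.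

**Step 10**
Reactants: 20 bromo allylic alcohol
Product: 21 tert-butyl{[(2E)-5-bromo-2-methylpent-2-en-1-yl]oxy}dimethylsilane
Conditions: TBSCl, imidazole, CH2Cl2, rt
Reagents that add atoms: tert-butyl(chloro)dimethylsilane, CC(C)(C)[Si](C)(C)Cl
Why: Routine silylation of the primary allylic alcohol with a silyl chloride and imidazole.

**Step 11**
Reactants: 21 silyl ether bromide; 18 bromo oxepine
Product: 23 tert-butyl (2S)-6-[(3E)-5-{[tert-butyl(dimethyl)silyl]oxy}-4-methylpent-3-en-1-yl]-2-(2-methoxy-2-oxoethyl)-2,3,4,7-tetrahydrooxepine-2-carboxylate, via alkylzinc bromide 22 (not isolated)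
Conditions: 21, Zn, I2 (5 mol%), DMA, 80 °C; then 18, PdCl2(dppf) (5 mol%), THF/DMA, 50 °C
Reagents that add atoms: none
Why: Negishi coupling: iodine-activated zinc inserts into the primary C–Br bond and the alkylzinc bromide couples with the cyclic bromoalkene under PdCl2(dppf), whose wide bite angle favours reductive elimination over β-hydride elimination; both esters, the silyl ether and the remote alkene tolerate organozinc reagents, and both alkene geometries are retained.

**Step 12**
Reactants: 23 coupled diester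
Product: 24 tert-butyl (2S)-6-[(3E)-5-{[tert-butyl(dimethyl)silyl]oxy}-4-methylpent-3-en-1-yl]-2-{2-[methoxy(methyl)amino]-2-oxoethyl}-2,3,4,7-tetrahydrooxepine-2-carboxylate
Conditions: MeNHOMe·HCl (1.6 equiv), i-PrMgCl (3.2 equiv), THF, −20 → 0 °C
Reagents that add atoms: N,O-dimethylhydroxylamine hydrochloride, CNOC.Cl
Why: Weinreb amidation of the unhindered CH2CO2Me group by the magnesium amide formed in situ; the tert-butyl ester on the fully substituted C2 cannot be attacked, which is why the two esters are assigned this way.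

**Step 13**
Reactants: 25 2-bromobenzene-1,4-diol
Product: 26 [(2-bromo-1,4-phenylene)bis(oxy)]bis[tert-butyl(dimethyl)silane]
Conditions: TBSCl (2.4 equiv), imidazole, DMF, rt
Reagents that add atoms: tert-butyl(chloro)dimethylsilane, CC(C)(C)[Si](C)(C)Cl
Why: Routine bis-silylation of the hydroquinone, giving an aryl bromide suited to magnesium insertion.

**Step 14**
Reactants: 26 bis-silylated aryl bromide; 24 Weinreb amide
Product: 28 tert-butyl (2S)-2-[2-(2,5-bis{[tert-butyl(dimethyl)silyl]oxy}phenyl)-2-oxoethyl]-6-[(3E)-5-{[tert-butyl(dimethyl)silyl]oxy}-4-methylpent-3-en-1-yl]-2,3,4,7-tetrahydrooxepine-2-carboxylate, via arylmagnesium bromide 27 (not isolated)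
Conditions: 26, Mg, LiCl, THF, rt; then 24, 0 °C → rt
Reagents that add atoms: none
Why: Weinreb ketone synthesis: the aryl Grignard reagent adds once to the amide and the magnesium-chelated tetrahedral adduct collapses to the aryl ketone only on work-up, while the hindered tert-butyl ester is left alone.

**Step 15**
Reactants: 28 tris-silylated ketone
Product: 29 tert-butyl (2S)-2-[2-(2,5-bis{[tert-butyl(dimethyl)silyl]oxy}phenyl)-2-oxoethyl]-6-[(3E)-5-hydroxy-4-methylpent-3-en-1-yl]-2,3,4,7-tetrahydrooxepine-2-carboxylate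
Conditions: CSA (10 mol%), MeOH/CH2Cl2 (1:1), 0 °C
Reagents that add atoms: none
Why: Acid-catalysed methanolysis cleaves the primary alkyl silyl ether much faster than aryl silyl ethers, which resist acid, so only the allylic alcohol should be released; tert-butyl ester and β-alkoxy ketone are stable to these conditions.

**Step 16**
Reactants: 29 allylic alcohol; 30 (2E)-3-(4-hydroxyphenyl)prop-2-enoic acid (p-coumaric acid)
Product: 31 tert-butyl (2S)-2-[2-(2,5-bis{[tert-butyl(dimethyl)silyl]oxy}phenyl)-2-oxoethyl]-6-[(3E)-5-{[(2E)-3-(4-hydroxyphenyl)prop-2-enoyl]oxy}-4-methylpent-3-en-1-yl]-2,3,4,7-tetrahydrooxepine-2-carboxylate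
Conditions: PPh3, DIAD, THF, 0 °C → rt
Reagents that add atoms: none
Why: Mitsunobu esterification: the primary allylic alcohol is activated as its alkoxyphosphonium ion and displaced at carbon by the carboxylate, which is far more acidic than the phenol of the same acid and therefore should react chemoselectively without phenol protection; direct displacement at the primary carbon leaves the E alkene in place.

**Step 17**
Reactants: 31 protected coumarate
Product: 33 (2S)-2-[2-(2,5-dihydroxyphenyl)-2-oxoethyl]-6-[(3E)-5-{[(2E)-3-(4-hydroxyphenyl)prop-2-enoyl]oxy}-4-methylpent-3-en-1-yl]-2,3,4,7-tetrahydrooxepine-2-carboxylic acid, via silylated acid 32 (not isolated)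
Conditions: TFA/CH2Cl2 (1:4), 0 °C → rt; evaporate; then HF·pyridine, pyridine, THF, 0 °C → rt
Reagents that add atoms: none
Why: Acidolysis of the tert-butyl ester (loss of 2-methylpropene) and, after evaporation, fluoride cleavage of the two aryl silyl ethers; no base is used, so the coumarate ester and the β-alkoxy ketone, which could open by retro-oxa-Michael elimination, are not endangered, and C2 has no acidic hydrogen.

**Compound list**

1 | 5-bromopent-1-ene | C=CCCCBr | starting material
2 | di-tert-butyl oxalate | CC(C)(C)OC(=O)C(=O)OC(C)(C)C | starting material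
3 | pent-4-enylmagnesium bromide (formed in situ) | C=CCCC[Mg]Br | intermediate
4 | tert-butyl 2-oxohept-6-enoate | C=CCCCC(=O)C(=O)OC(C)(C)C | intermediate
5 | methyl acetate | COC(C)=O | starting material
6 | lithium 1-methoxyethenolate (formed in situ) | C=C(OC)O[Li] | intermediate
7 | 1-methoxy-1-(trimethylsilyloxy)ethene | C=C(OC)O[Si](C)(C)C | intermediate
8 | 1-tert-butyl 4-methyl (2S)-2-(pent-4-en-1-yl)-2-[(trimethylsilyl)oxy]butanedioate (formed in situ) | C=CCCC[C@](CC(=O)OC)(C(=O)OC(C)(C)C)O[Si](C)(C)C | intermediate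
9 | 1-tert-butyl 4-methyl (2S)-2-hydroxy-2-(pent-4-en-1-yl)butanedioate | C=CCCC[C@](CC(=O)OC)(C(=O)OC(C)(C)C)O | intermediate
10 | 1-tert-butyl 4-methyl (2S)-2-hydroxy-2-(4-oxobutyl)butanedioate (formed in situ) | O=CCCC[C@](CC(=O)OC)(C(=O)OC(C)(C)C)O | intermediate
11 | tert-butyl (2S)-6-hydroxy-2-(2-methoxy-2-oxoethyl)oxane-2-carboxylate (both C6 epimers) | OC1CCC[C@](CC(=O)OC)(C(=O)OC(C)(C)C)O1 | intermediate
12 | tert-butyl (2S)-6-[(methanesulfonyl)oxy]-2-(2-methoxy-2-oxoethyl)oxane-2-carboxylate (formed in situ) | CS(=O)(=O)OC1CCC[C@](CC(=O)OC)(C(=O)OC(C)(C)C)O1 | intermediate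
13 | tert-butyl (2S)-2-(2-methoxy-2-oxoethyl)-3,4-dihydro-2H-pyran-2-carboxylate | C1=CCC[C@](CC(=O)OC)(C(=O)OC(C)(C)C)O1 | intermediate
14 | bromoform | BrC(Br)Br | starting material
15 | tert-butyl (1S,3S,6R)-7,7-dibromo-3-(2-methoxy-2-oxoethyl)-2-oxabicyclo[4.1.0]heptane-3-carboxylate (cis-fused; drawn isomer, formed with its (1R,3S,6S) diastereomer; key-step precursor) | BrC1(Br)[C@@H]2CC[C@](CC(=O)OC)(C(=O)OC(C)(C)C)O[C@H]12 | intermediate
16 | (2S)-6-bromo-2-(tert-butoxycarbonyl)-2-(2-methoxy-2-oxoethyl)-3,4-dihydro-2H-oxepin-1-ium (formed in situ in step 7; the same ion is passed through again in step 8) | BrC1=CCC[C@](CC(=O)OC)(C(=O)OC(C)(C)C)[O+]=C1 | intermediate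
17 | tert-butyl (2S,7S)-6-bromo-7-methoxy-2-(2-methoxy-2-oxoethyl)-2,3,4,7-tetrahydrooxepine-2-carboxylate (drawn epimer, formed with its (2S,7R) epimer; key-step product) | BrC1=CCC[C@](CC(=O)OC)(C(=O)OC(C)(C)C)O[C@@H]1OC | intermediate
18 | tert-butyl (2S)-6-bromo-2-(2-methoxy-2-oxoethyl)-2,3,4,7-tetrahydrooxepine-2-carboxylate | BrC1=CCC[C@](CC(=O)OC)(C(=O)OC(C)(C)C)OC1 | intermediate
19 | 5-bromo-2-methylpent-2-ene | CC(C)=CCCBr | starting material
20 | (2E)-5-bromo-2-methylpent-2-en-1-ol | C/C(=C\CCBr)CO | intermediate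
21 | tert-butyl{[(2E)-5-bromo-2-methylpent-2-en-1-yl]oxy}dimethylsilane | C/C(=C\CCBr)CO[Si](C)(C)C(C)(C)C | intermediate
22 | bromo[(3E)-5-{[tert-butyl(dimethyl)silyl]oxy}-4-methylpent-3-en-1-yl]zinc (formed in situ) | C/C(=C\CC[Zn]Br)CO[Si](C)(C)C(C)(C)C | intermediate
23 | tert-butyl (2S)-6-[(3E)-5-{[tert-butyl(dimethyl)silyl]oxy}-4-methylpent-3-en-1-yl]-2-(2-methoxy-2-oxoethyl)-2,3,4,7-tetrahydrooxepine-2-carboxylate | C/C(=C\CCC1=CCC[C@](CC(=O)OC)(C(=O)OC(C)(C)C)OC1)CO[Si](C)(C)C(C)(C)C | intermediate
24 | tert-butyl (2S)-6-[(3E)-5-{[tert-butyl(dimethyl)silyl]oxy}-4-methylpent-3-en-1-yl]-2-{2-[methoxy(methyl)amino]-2-oxoethyl}-2,3,4,7-tetrahydrooxepine-2-carboxylate | C/C(=C\CCC1=CCC[C@](CC(=O)N(C)OC)(C(=O)OC(C)(C)C)OC1)CO[Si](C)(C)C(C)(C)C | intermediate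
25 | 2-bromobenzene-1,4-diol | Oc1ccc(O)c(Br)c1 | starting material
26 | [(2-bromo-1,4-phenylene)bis(oxy)]bis[tert-butyl(dimethyl)silane] | Brc1cc(O[Si](C)(C)C(C)(C)C)ccc1O[Si](C)(C)C(C)(C)C | intermediate
27 | (2,5-bis{[tert-butyl(dimethyl)silyl]oxy}phenyl)magnesium bromide (formed in situ) | Br[Mg]c1cc(O[Si](C)(C)C(C)(C)C)ccc1O[Si](C)(C)C(C)(C)C | intermediate
28 | tert-butyl (2S)-2-[2-(2,5-bis{[tert-butyl(dimethyl)silyl]oxy}phenyl)-2-oxoethyl]-6-[(3E)-5-{[tert-butyl(dimethyl)silyl]oxy}-4-methylpent-3-en-1-yl]-2,3,4,7-tetrahydrooxepine-2-carboxylate | C/C(=C\CCC1=CCC[C@](CC(=O)c2cc(O[Si](C)(C)C(C)(C)C)ccc2O[Si](C)(C)C(C)(C)C)(C(=O)OC(C)(C)C)OC1)CO[Si](C)(C)C(C)(C)C | intermediate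
29 | tert-butyl (2S)-2-[2-(2,5-bis{[tert-butyl(dimethyl)silyl]oxy}phenyl)-2-oxoethyl]-6-[(3E)-5-hydroxy-4-methylpent-3-en-1-yl]-2,3,4,7-tetrahydrooxepine-2-carboxylate | C/C(=C\CCC1=CCC[C@](CC(=O)c2cc(O[Si](C)(C)C(C)(C)C)ccc2O[Si](C)(C)C(C)(C)C)(C(=O)OC(C)(C)C)OC1)CO | intermediate
30 | (2E)-3-(4-hydroxyphenyl)prop-2-enoic acid (p-coumaric acid) | OC(=O)/C=C/c1ccc(O)cc1 | starting material
31 | tert-butyl (2S)-2-[2-(2,5-bis{[tert-butyl(dimethyl)silyl]oxy}phenyl)-2-oxoethyl]-6-[(3E)-5-{[(2E)-3-(4-hydroxyphenyl)prop-2-enoyl]oxy}-4-methylpent-3-en-1-yl]-2,3,4,7-tetrahydrooxepine-2-carboxylate | C/C(=C\CCC1=CCC[C@](CC(=O)c2cc(O[Si](C)(C)C(C)(C)C)ccc2O[Si](C)(C)C(C)(C)C)(C(=O)OC(C)(C)C)OC1)COC(=O)/C=C/c1ccc(O)cc1 | intermediate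
32 | (2S)-2-[2-(2,5-bis{[tert-butyl(dimethyl)silyl]oxy}phenyl)-2-oxoethyl]-6-[(3E)-5-{[(2E)-3-(4-hydroxyphenyl)prop-2-enoyl]oxy}-4-methylpent-3-en-1-yl]-2,3,4,7-tetrahydrooxepine-2-carboxylic acid (formed in situ) | C/C(=C\CCC1=CCC[C@](CC(=O)c2cc(O[Si](C)(C)C(C)(C)C)ccc2O[Si](C)(C)C(C)(C)C)(C(=O)O)OC1)COC(=O)/C=C/c1ccc(O)cc1 | intermediate
33 | (2S)-2-[2-(2,5-dihydroxyphenyl)-2-oxoethyl]-6-[(3E)-5-{[(2E)-3-(4-hydroxyphenyl)prop-2-enoyl]oxy}-4-methylpent-3-en-1-yl]-2,3,4,7-tetrahydrooxepine-2-carboxylic acid | C/C(=C\CCC1=CCC[C@](CC(=O)c2cc(O)ccc2O)(C(=O)O)OC1)COC(=O)/C=C/c1ccc(O)cc1 | target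

**Step count.** Total: 17 steps. Longest linear sequence: 13 steps (1, 3–8, 11, 12, 14–17, from 5-bromopent-1-ene); the ketene acetal (step 2), the side chain (steps 9, 10) and the arene (step 13) are made in parallel.

**Steps most likely to fail**

1. Step 7. The oxygen-activated dibromide may begin to ionise before silver and methanol are in control, during its preparation, concentration or storage. Bromide return, proton loss from C4 and hydrolysis would then compete with methanol capture, and the mixed acetal would not form cleanly. The fallback sets out from 13 and comes back at 23; it uses the dichloro series, whose adduct opens only when forced. Dichlorocarbene generated without base (Cl3CCO2Na, DME, reflux) should give the storable dichlorocyclopropane F1. AgBF4 with 2,6-lutidine in methanol at 50 °C should open it to the chloro methoxy oxepine F2. Et3SiH/BF3·OEt2 as in step 8 should give the chloro oxepine F3. The chloroalkene is then coupled with alkylzinc 22 using Pd[P(t-Bu)3]2 in THF/NMP at 80 °C, a catalyst suited to alkenyl chlorides, giving 23.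

2. Step 6. The alkoxide that generates the carbene may also enolise the arm ester, whose β-oxygen is an enol-ether oxygen and therefore a good leaving group, so the ring could open by β-elimination. It could also exchange the methyl ester for tert-butyl, which would erase the difference between the two esters. The fallback sets out from 13 and comes back at 15: alkoxide is given up, and CBr2 is transferred from phenyl(tribromomethyl)mercury, PhHgCBr3, triggered by NaI in DME at −10 °C → rt, a neutral carbene-transfer reagent. This fallback makes no new compound (F0).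

3. Step 17. The acid stage must last long enough to cleave a hindered, electron-poor tert-butyl ester. Meanwhile the trisubstituted alkenes can be protonated (trifluoroacetate addition, lactonisation of the freed C2 acid onto C6) and the allylic coumarate can ionise. The fallback sets out from 18 and comes back at 33; it moves the acid step to 18, the one intermediate whose alkene is deactivated by bromine and which has no other acid-sensitive group. TFA/CH2Cl2 should give the bromo oxepine acid F4. 2-(Trimethylsilyl)ethanol with EDC·HCl and DMAP should give the silylethyl ester F5. Steps 11, 12, 14, 15 and 16 are repeated in this series, giving in turn the coupled diester F6, the Weinreb amide F7, the aryl ketone F8, the allylic alcohol F9 and the coumarate F10. The C2 ester is now only hindered, not inert, so the analogues of steps 12 and 14 are run at the lowest workable temperature. TASF in DMF then removes the silylethyl ester and both aryl silyl ethers in one non-acidic operation to give 33, at the cost of two extra steps.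

**Further compounds**

F1 | step 7 | tert-butyl (1S,3S,6R)-7,7-dichloro-3-(2-methoxy-2-oxoethyl)-2-oxabicyclo[4.1.0]heptane-3-carboxylate (cis-fused, drawn isomer of two) | ClC1(Cl)[C@@H]2CC[C@](CC(=O)OC)(C(=O)OC(C)(C)C)O[C@H]12
F2 | step 7 | tert-butyl (2S,7S)-6-chloro-7-methoxy-2-(2-methoxy-2-oxoethyl)-2,3,4,7-tetrahydrooxepine-2-carboxylate (drawn epimer of two) | ClC1=CCC[C@](CC(=O)OC)(C(=O)OC(C)(C)C)O[C@@H]1OC
F3 | step 7 | tert-butyl (2S)-6-chloro-2-(2-methoxy-2-oxoethyl)-2,3,4,7-tetrahydrooxepine-2-carboxylate | ClC1=CCC[C@](CC(=O)OC)(C(=O)OC(C)(C)C)OC1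
F0 | step 6 | none | none
F4 | step 17 | (2S)-6-bromo-2-(2-methoxy-2-oxoethyl)-2,3,4,7-tetrahydrooxepine-2-carboxylic acid | BrC1=CCC[C@](CC(=O)OC)(C(=O)O)OC1
F5 | step 17 | 2-(trimethylsilyl)ethyl (2S)-6-bromo-2-(2-methoxy-2-oxoethyl)-2,3,4,7-tetrahydrooxepine-2-carboxylate | BrC1=CCC[C@](CC(=O)OC)(C(=O)OCC[Si](C)(C)C)OC1
F6 | step 17 | 2-(trimethylsilyl)ethyl (2S)-6-[(3E)-5-{[tert-butyl(dimethyl)silyl]oxy}-4-methylpent-3-en-1-yl]-2-(2-methoxy-2-oxoethyl)-2,3,4,7-tetrahydrooxepine-2-carboxylate | C/C(=C\CCC1=CCC[C@](CC(=O)OC)(C(=O)OCC[Si](C)(C)C)OC1)CO[Si](C)(C)C(C)(C)C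
F7 | step 17 | 2-(trimethylsilyl)ethyl (2S)-6-[(3E)-5-{[tert-butyl(dimethyl)silyl]oxy}-4-methylpent-3-en-1-yl]-2-{2-[methoxy(methyl)amino]-2-oxoethyl}-2,3,4,7-tetrahydrooxepine-2-carboxylate | C/C(=C\CCC1=CCC[C@](CC(=O)N(C)OC)(C(=O)OCC[Si](C)(C)C)OC1)CO[Si](C)(C)C(C)(C)C
F8 | step 17 | 2-(trimethylsilyl)ethyl (2S)-2-[2-(2,5-bis{[tert-butyl(dimethyl)silyl]oxy}phenyl)-2-oxoethyl]-6-[(3E)-5-{[tert-butyl(dimethyl)silyl]oxy}-4-methylpent-3-en-1-yl]-2,3,4,7-tetrahydrooxepine-2-carboxylate | C/C(=C\CCC1=CCC[C@](CC(=O)c2cc(O[Si](C)(C)C(C)(C)C)ccc2O[Si](C)(C)C(C)(C)C)(C(=O)OCC[Si](C)(C)C)OC1)CO[Si](C)(C)C(C)(C)C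
F9 | step 17 | 2-(trimethylsilyl)ethyl (2S)-2-[2-(2,5-bis{[tert-butyl(dimethyl)silyl]oxy}phenyl)-2-oxoethyl]-6-[(3E)-5-hydroxy-4-methylpent-3-en-1-yl]-2,3,4,7-tetrahydrooxepine-2-carboxylate | C/C(=C\CCC1=CCC[C@](CC(=O)c2cc(O[Si](C)(C)C(C)(C)C)ccc2O[Si](C)(C)C(C)(C)C)(C(=O)OCC[Si](C)(C)C)OC1)CO
F10 | step 17 | 2-(trimethylsilyl)ethyl (2S)-2-[2-(2,5-bis{[tert-butyl(dimethyl)silyl]oxy}phenyl)-2-oxoethyl]-6-[(3E)-5-{[(2E)-3-(4-hydroxyphenyl)prop-2-enoyl]oxy}-4-methylpent-3-en-1-yl]-2,3,4,7-tetrahydrooxepine-2-carboxylate | C/C(=C\CCC1=CCC[C@](CC(=O)c2cc(O[Si](C)(C)C(C)(C)C)ccc2O[Si](C)(C)C(C)(C)C)(C(=O)OCC[Si](C)(C)C)OC1)COC(=O)/C=C/c1ccc(O)cc1
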